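Ring A is grown onto the ether oxygen instead of being joined to ring B as a finished arene. The disconnection cuts C1–C2, C2–C3, C4–C5 and C5–C6 of ring A and leads back to methoxyacetylene and an α-diazo enone that already carries ring B as an enol ether. One photochemical–thermal cascade (Wolff rearrangement, ketene–alkyne [2+2] addition, four-electron opening of the cyclobutenone, six-electron ring closure) builds ring A. It exploits the ring A pattern: C5–OH next to the aryloxy carbon C6 and meta to C3–OMe, with the CH2O arm on C1. The precursor is an (E)-β-aryloxy-α-(silyloxymethyl)vinyl diazomethyl ketone with the ring B phenol masked as a silyl ether.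

Key step: step 10

Remark: ring A is numbered C1 (carries CH2O), C3 (OMe), C5 (OH), C6 (aryloxy carbon); ring B is the methyl benzoate ring; TBDPS = tert-butyldiphenylsilyl, TIPS = triisopropylsilyl.
Remark: methyl 2,6-dihydroxy-4-methylbenzoate and 2-chloro-1,1-dimethoxyethane are taken as purchasable; methoxyacetylene is volatile and is made in step 9.
Remark: both protecting groups are silyl ethers, so that acid can remove the tert-butyl ester in step 6 and one fluoride treatment frees every hydroxyl before the palmitate is attached; no Lewis acid then meets the benzylic ester.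

Step 1
Reactants: 1 methyl 2,6-dihydroxy-4-methylbenzoate
Product: 2 methyl 2-hydroxy-4-methyl-6-[(triisopropylsilyl)oxy]benzoate
Conditions: TIPSCl (1.05 equiv), imidazole, DMF, 0 °C → rt
Reagents that add atoms: triisopropylsilyl chloride, CC(C)[Si](Cl)(C(C)C)C(C)C
Why: Phenol silylation of one of two equivalent hydroxyls; once the first silyl group is on, the remaining hydroxyl is hydrogen-bonded to the ester carbonyl and shielded, so the reaction should stop at the monoether.

Step 2
Reactants: 3 tert-butyl 3-hydroxypropanoate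
Product: 4 tert-butyl 3-[(tert-butyldiphenylsilyl)oxy]propanoate
Conditions: TBDPSCl, imidazole, CH2Cl2, rt
Reagents that add atoms: tert-butyldiphenylsilyl chloride, CC(C)(C)[Si](Cl)(c1ccccc1)c1ccccc1
Why: Standard silyl ether formation at a primary alcohol; TBDPS is chosen because it survives the acidolysis of the tert-butyl ester in step 6.

Step 3
Reactants: 4 tert-butyl 3-[(tert-butyldiphenylsilyl)oxy]propanoate
Product: 5 tert-butyl 2-formyl-3-[(tert-butyldiphenylsilyl)oxy]propanoate (racemic, in equilibrium with its enol)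
Conditions: LiN(iPr)2, THF, –78 °C; HCO2CH2CF3, –78 °C; AcOH
Reagents that add atoms: 2,2,2-trifluoroethyl formate, O=COCC(F)(F)F
Why: Crossed Claisen formylation of the ester lithium enolate, a classical reaction of 3-alkoxypropanoates; the fast formyl donor should trap the enolate at –78 °C before it can expel silanolate, and the product then rests as its stabilized enolate until the quench.

Step 4
Reactants: 5 tert-butyl 2-formyl-3-[(tert-butyldiphenylsilyl)oxy]propanoate
Product: 6 tert-butyl (2E)-2-{[(tert-butyldiphenylsilyl)oxy]methyl}-3-(tosyloxy)prop-2-enoate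
Conditions: TsCl, N-methylimidazole, Et3N, MeCN, 0 °C
Reagents that add atoms: p-toluenesulfonyl chloride, Cc1ccc(cc1)S(Cl)(=O)=O
Why: O-Sulfonylation of the formyl ester enol under non-chelating amine conditions, which should give the E enol tosylate (tosyloxy group trans to the ester).

Step 5
Reactants: 6 tert-butyl (2E)-2-{[(tert-butyldiphenylsilyl)oxy]methyl}-3-(tosyloxy)prop-2-enoate; 2 methyl 2-hydroxy-4-methyl-6-[(triisopropylsilyl)oxy]benzoate
Product: 7 tert-butyl (2E)-2-{[(tert-butyldiphenylsilyl)oxy]methyl}-3-{2-(methoxycarbonyl)-5-methyl-3-[(triisopropylsilyl)oxy]phenoxy}prop-2-enoate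
Conditions: NaH, THF, 0 °C; then 6, DMF, rt
Reagents that add atoms: none
Why: Addition–elimination (nucleophilic vinylic substitution) of the phenoxide at the β-carbon of the acrylate with loss of tosylate; retention and thermodynamic preference both point to the E enol ether, and the crowded ring B oxygen is bonded to an activated alkene CH, not to an arene carbon.

Step 6
Reactants: 7 tert-butyl (2E)-2-{[(tert-butyldiphenylsilyl)oxy]methyl}-3-{2-(methoxycarbonyl)-5-methyl-3-[(triisopropylsilyl)oxy]phenoxy}prop-2-enoate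
Product: 8 (2E)-2-{[(tert-butyldiphenylsilyl)oxy]methyl}-3-{2-(methoxycarbonyl)-5-methyl-3-[(triisopropylsilyl)oxy]phenoxy}prop-2-enoic acid
Conditions: CF3CO2H/CH2Cl2 (1:4), 0 °C → rt
Reagents that add atoms: none
Why: Acidolysis of the tert-butyl ester through the tert-butyl cation; the push–pull enol ether, the primary TBDPS ether, the aryl TIPS ether and the hindered methyl ester should all tolerate trifluoroacetic acid.

Step 7
Reactants: 8 (2E)-2-{[(tert-butyldiphenylsilyl)oxy]methyl}-3-{2-(methoxycarbonyl)-5-methyl-3-[(triisopropylsilyl)oxy]phenoxy}prop-2-enoic acid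
Product: 10 methyl 2-{[(1E)-2-{[(tert-butyldiphenylsilyl)oxy]methyl}-3-oxobut-1-en-1-yl]oxy}-4-methyl-6-[(triisopropylsilyl)oxy]benzoate, via acid chloride 9 (not isolated)
Conditions: (COCl)2, DMF (cat.), CH2Cl2, 0 °C → rt; evaporate; MeZnCl, Pd(PPh3)4 (5 mol %), THF, 0 °C → rt
Reagents that add atoms: methylzinc chloride, C[Zn]Cl; oxalyl chloride, O=C(Cl)C(Cl)=O (chlorine of 9 only)
Why: Acid chloride formation followed by Negishi ketone synthesis (acyl–palladium, transmetalation from zinc, reductive elimination); the organozinc should leave both esters and the β-aryloxy enone alone, and the E geometry holds the acyl group away from ring B.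

Step 8
Reactants: 10 methyl 2-{[(1E)-2-{[(tert-butyldiphenylsilyl)oxy]methyl}-3-oxobut-1-en-1-yl]oxy}-4-methyl-6-[(triisopropylsilyl)oxy]benzoate
Product: 12 methyl 2-{[(1E)-4-diazo-2-{[(tert-butyldiphenylsilyl)oxy]methyl}-3-oxobut-1-en-1-yl]oxy}-4-methyl-6-[(triisopropylsilyl)oxy]benzoate, via trifluoroacetyl diketone 11 (not isolated)
Conditions: LiN(SiMe3)2, THF, –78 °C; CF3CO2CH2CF3; aq. HCl work-up; then MsN3, Et3N, H2O, MeCN, rt
Reagents that add atoms: methanesulfonyl azide, CS(=O)(=O)N=[N+]=[N-]; 2,2,2-trifluoroethyl trifluoroacetate, O=C(OCC(F)(F)F)C(F)(F)F (trifluoroacetyl group of 11 only)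
Why: Detrifluoroacetylative diazo transfer (kinetic enolization at the methyl group, the only acidic site, then trifluoroacetylation and sulfonyl azide transfer), used because acylation of diazomethane by conjugated acyl chlorides is unreliable owing to dipolar cycloaddition at the C=C bond.

Step 9
Reactants: 13 2-chloro-1,1-dimethoxyethane
Product: 15 methoxyacetylene, via sodium methoxyacetylide 14 (not isolated)
Conditions: NaNH2 (3 equiv), liq. NH3, –33 °C; then cold sat. aq. NaCl; distil into a –78 °C trap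
Reagents that add atoms: sodium amide, [Na+].[NH2-] (sodium of 14 only)
Why: Amide-induced twofold elimination (HCl, then methanol) gives the sodium acetylide of the ynol ether, which is protonated on the quench; this is the standard preparation of alkoxyacetylenes from chloroacetaldehyde acetals.

Step 10
Reactants: 12 methyl 2-{[(1E)-4-diazo-2-{[(tert-butyldiphenylsilyl)oxy]methyl}-3-oxobut-1-en-1-yl]oxy}-4-methyl-6-[(triisopropylsilyl)oxy]benzoate; 15 methoxyacetylene
Product: 20 methyl 2-(2-{[(tert-butyldiphenylsilyl)oxy]methyl}-6-hydroxy-4-methoxyphenoxy)-4-methyl-6-[(triisopropylsilyl)oxy]benzoate, via vinylketene 16 (not isolated), via 4-vinylcyclobutenone 17 (not isolated), via dienylketene 18 (not isolated), via cyclohexa-2,4-dienone 19 (not isolated)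
Conditions: hν (300 nm), 15 (5 equiv), ClCH2CH2Cl, 10 °C, sealed tube; then 80 °C
Reagents that add atoms: none
Why: Light expels N2 from 12 and the alkenyl group shifts to the carbene carbon (Wolff rearrangement, C1–C2) to give vinylketene 16; its ketene C=C adds to 15 in a [2+2] cycloaddition (C4–C5 and C2–C3) to give 17, whose four-electron electrocyclic opening gives dienylketene 18. Ring A then closes by a thermal disrotatory six-electron electrocyclization of 18 (C5–C6) to dienone 19, and tautomerization to the phenol makes the sequence irreversible. The closest known reaction is the Danheiser benzannulation in its photochemical diazo ketone form with alkoxyacetylenes; a vinylketene with an aryloxy group at its terminus has not been put through it, which is why the risk of the route is placed here. No stereocenter survives, since the sp3 carbons of 17 and 19 are erased on aromatization. The step needs regiocontrol in the [2+2] event, and the polarization of the ynol ether secures it: its nucleophilic CH carbon bonds to the ketene carbonyl carbon, so OMe ends meta to the new C5–OH and C5 sits next to the aryloxy carbon C6. The E enol ether keeps the aryloxy group on the outside of the closing triene, and the excess of 15 should keep ketene 16 from being captured by phenol 20.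

Step 11
Reactants: 20 methyl 2-(2-{[(tert-butyldiphenylsilyl)oxy]methyl}-6-hydroxy-4-methoxyphenoxy)-4-methyl-6-[(triisopropylsilyl)oxy]benzoate
Product: 21 methyl 2-hydroxy-6-[2-hydroxy-6-(hydroxymethyl)-4-methoxyphenoxy]-4-methylbenzoate
Conditions: Bu4NF, AcOH, THF, 0 °C → rt
Reagents that add atoms: none
Why: Fluoride-induced desilylation of both ethers (aryl TIPS fast, primary TBDPS slower); acetic acid buffers the phenoxides so that the ester-activated diaryl ether next to a phenol is not exposed to base.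

Step 12
Reactants: 21 methyl 2-hydroxy-6-[2-hydroxy-6-(hydroxymethyl)-4-methoxyphenoxy]-4-methylbenzoate; 22 palmitic acid
Product: 23 Betaethrin E, methyl 2-{2-[(hexadecanoyloxy)methyl]-6-hydroxy-4-methoxyphenoxy}-6-hydroxy-4-methylbenzoate
Conditions: PPh3, DIAD, THF, 0 °C → rt
Reagents that add atoms: none
Why: Mitsunobu esterification: the primary alcohol is activated as an alkoxyphosphonium ion and only the most acidic partner, the carboxylic acid, is deprotonated, so palmitate should attack the benzylic carbon while both phenols stay free.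

Compound list
1 | methyl 2,6-dihydroxy-4-methylbenzoate | COC(=O)c1c(O)cc(C)cc1O | starting material
2 | methyl 2-hydroxy-4-methyl-6-[(triisopropylsilyl)oxy]benzoate | COC(=O)c1c(O)cc(C)cc1O[Si](C(C)C)(C(C)C)C(C)C | intermediate
3 | tert-butyl 3-hydroxypropanoate | CC(C)(C)OC(=O)CCO | starting material
4 | tert-butyl 3-[(tert-butyldiphenylsilyl)oxy]propanoate | CC(C)(C)OC(=O)CCO[Si](c1ccccc1)(c1ccccc1)C(C)(C)C | intermediate
5 | tert-butyl 2-formyl-3-[(tert-butyldiphenylsilyl)oxy]propanoate (racemic, enolizable) | CC(C)(C)OC(=O)C(C=O)CO[Si](c1ccccc1)(c1ccccc1)C(C)(C)C | intermediate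
6 | tert-butyl (2E)-2-{[(TBDPS)oxy]methyl}-3-(tosyloxy)prop-2-enoate | CC(C)(C)OC(=O)/C(CO[Si](c1ccccc1)(c1ccccc1)C(C)(C)C)=C/OS(=O)(=O)c1ccc(C)cc1 | intermediate
7 | tert-butyl (2E)-2-{[(TBDPS)oxy]methyl}-3-{2-(methoxycarbonyl)-5-methyl-3-[(TIPS)oxy]phenoxy}prop-2-enoate | CC(C)(C)OC(=O)/C(CO[Si](c1ccccc1)(c1ccccc1)C(C)(C)C)=C/Oc1cc(C)cc(O[Si](C(C)C)(C(C)C)C(C)C)c1C(=O)OC | intermediate
8 | (2E)-2-{[(TBDPS)oxy]methyl}-3-{2-(methoxycarbonyl)-5-methyl-3-[(TIPS)oxy]phenoxy}prop-2-enoic acid | OC(=O)/C(CO[Si](c1ccccc1)(c1ccccc1)C(C)(C)C)=C/Oc1cc(C)cc(O[Si](C(C)C)(C(C)C)C(C)C)c1C(=O)OC | intermediate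
9 | (2E)-2-{[(TBDPS)oxy]methyl}-3-{2-(methoxycarbonyl)-5-methyl-3-[(TIPS)oxy]phenoxy}prop-2-enoyl chloride | ClC(=O)/C(CO[Si](c1ccccc1)(c1ccccc1)C(C)(C)C)=C/Oc1cc(C)cc(O[Si](C(C)C)(C(C)C)C(C)C)c1C(=O)OC | intermediate
10 | methyl 2-{[(1E)-2-{[(TBDPS)oxy]methyl}-3-oxobut-1-en-1-yl]oxy}-4-methyl-6-[(TIPS)oxy]benzoate | CC(=O)/C(CO[Si](c1ccccc1)(c1ccccc1)C(C)(C)C)=C/Oc1cc(C)cc(O[Si](C(C)C)(C(C)C)C(C)C)c1C(=O)OC | intermediate
11 | methyl 2-{[(1E)-2-{[(TBDPS)oxy]methyl}-6,6,6-trifluoro-3,5-dioxohex-1-en-1-yl]oxy}-4-methyl-6-[(TIPS)oxy]benzoate (drawn as the diketone) | O=C(CC(=O)C(F)(F)F)/C(CO[Si](c1ccccc1)(c1ccccc1)C(C)(C)C)=C/Oc1cc(C)cc(O[Si](C(C)C)(C(C)C)C(C)C)c1C(=O)OC | intermediate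
12 | methyl 2-{[(1E)-4-diazo-2-{[(TBDPS)oxy]methyl}-3-oxobut-1-en-1-yl]oxy}-4-methyl-6-[(TIPS)oxy]benzoate | [N-]=[N+]=CC(=O)/C(CO[Si](c1ccccc1)(c1ccccc1)C(C)(C)C)=C/Oc1cc(C)cc(O[Si](C(C)C)(C(C)C)C(C)C)c1C(=O)OC | intermediate
13 | 2-chloro-1,1-dimethoxyethane (chloroacetaldehyde dimethyl acetal) | COC(CCl)OC | starting material
14 | sodium methoxyacetylide | [Na+].[C-]#COC | intermediate
15 | methoxyacetylene (methoxyethyne) | COC#C | intermediate
16 | vinylketene: methyl 2-{[(1Z)-2-{[(TBDPS)oxy]methyl}-4-oxobuta-1,3-dien-1-yl]oxy}-4-methyl-6-[(TIPS)oxy]benzoate | O=C=C/C(CO[Si](c1ccccc1)(c1ccccc1)C(C)(C)C)=C/Oc1cc(C)cc(O[Si](C(C)C)(C(C)C)C(C)C)c1C(=O)OC | intermediate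
17 | 4-vinylcyclobutenone: methyl 2-{[(1Z)-3-[(TBDPS)oxy]-2-(2-methoxy-4-oxocyclobut-2-en-1-yl)prop-1-en-1-yl]oxy}-4-methyl-6-[(TIPS)oxy]benzoate (racemic) | O=C1C=C(OC)C1/C(CO[Si](c1ccccc1)(c1ccccc1)C(C)(C)C)=C/Oc1cc(C)cc(O[Si](C(C)C)(C(C)C)C(C)C)c1C(=O)OC | intermediate
18 | dienylketene: methyl 2-{[(1Z,3E)-4-methoxy-2-{[(TBDPS)oxy]methyl}-6-oxohexa-1,3,5-trien-1-yl]oxy}-4-methyl-6-[(TIPS)oxy]benzoate | O=C=C\C(OC)=C/C(CO[Si](c1ccccc1)(c1ccccc1)C(C)(C)C)=C/Oc1cc(C)cc(O[Si](C(C)C)(C(C)C)C(C)C)c1C(=O)OC | intermediate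
19 | cyclohexa-2,4-dienone: methyl 2-({2-{[(TBDPS)oxy]methyl}-4-methoxy-6-oxocyclohexa-2,4-dien-1-yl}oxy)-4-methyl-6-[(TIPS)oxy]benzoate (racemic) | O=C1C=C(OC)C=C(CO[Si](c2ccccc2)(c2ccccc2)C(C)(C)C)C1Oc1cc(C)cc(O[Si](C(C)C)(C(C)C)C(C)C)c1C(=O)OC | intermediate
20 | methyl 2-(2-{[(TBDPS)oxy]methyl}-6-hydroxy-4-methoxyphenoxy)-4-methyl-6-[(TIPS)oxy]benzoate | COC(=O)c1c(O[Si](C(C)C)(C(C)C)C(C)C)cc(C)cc1Oc1c(O)cc(OC)cc1CO[Si](c1ccccc1)(c1ccccc1)C(C)(C)C | intermediate
21 | methyl 2-hydroxy-6-[2-hydroxy-6-(hydroxymethyl)-4-methoxyphenoxy]-4-methylbenzoate | COC(=O)c1c(O)cc(C)cc1Oc1c(O)cc(OC)cc1CO | intermediate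
22 | palmitic acid (hexadecanoic acid) | CCCCCCCCCCCCCCCC(=O)O | starting material
23 | Betaethrin E, methyl 2-{2-[(hexadecanoyloxy)methyl]-6-hydroxy-4-methoxyphenoxy}-6-hydroxy-4-methylbenzoate (no stereocenter) | CCCCCCCCCCCCCCCC(=O)OCc1cc(OC)cc(O)c1Oc1cc(C)cc(O)c1C(=O)OC | target

Total step count: 12. Longest linear sequence: 10 steps (3 → 4 → 5 → 6 → 7 → 8 → 10 → 12 → 20 → 21 → 23; steps 2–8 and 10–12).

Steps most likely to fail

Step 10. The Wolff step may be outrun by other photoreactions of the aryl enol ether (E/Z isomerization, cleavage of the vinyl–oxygen bond) or by secondary photolysis of 17 and 20. The vinylketene may also be captured by phenol already formed before it meets the volatile alkyne. Fallback: light is taken out and the ketene is made with base. Setting out from 12, a silver-benzoate-promoted Wolff rearrangement in wet THF (PhCO2Ag, Et3N, THF/H2O, dark) would give the homologous acid (3Z)-3-{[(TBDPS)oxy]methyl}-4-{2-(methoxycarbonyl)-5-methyl-3-[(TIPS)oxy]phenoxy}but-3-enoic acid F1. Neutral chlorination with 1-chloro-N,N,2-trimethylprop-1-en-1-amine would give (3Z)-3-{[(TBDPS)oxy]methyl}-4-{2-(methoxycarbonyl)-5-methyl-3-[(TIPS)oxy]phenoxy}but-3-enoyl chloride F2. Slow addition of Et3N to F2 and excess 15 in CH2Cl2 at 0 °C would generate 16 by dehydrochlorination and trap it as 17; warming to 80 °C would carry 17 through 18 and 19 to 20, where the route is rejoined.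

Step 3. The lithium enolate of 4 may expel tert-butyldiphenylsilanolate (β-elimination to tert-butyl acrylate) faster than it is formylated. Fallback: the carbon is added before the silyl group, through a dianion that has no leaving group. Setting out from 3, LiN(iPr)2 (2.2 equiv, THF, –78 → –20 °C) would give the alkoxide–enolate dianion, and gaseous formaldehyde would give the symmetric diol tert-butyl 3-hydroxy-2-(hydroxymethyl)propanoate F3. Monosilylation of one of its two equivalent hydroxyls (TBDPSCl, imidazole) would give tert-butyl 3-hydroxy-2-{[(TBDPS)oxy]methyl}propanoate F4. Dess–Martin oxidation (NaHCO3, CH2Cl2) of the remaining primary alcohol would give 5, where the route is rejoined.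

Step 12. The activated benzylic carbon may be attacked by a phenol oxygen of a second molecule (ether formation, oligomers) instead of by palmitate. Fallback: enzymatic esterification, in which the enzyme and not acidity tells alcohol from phenol. Setting out from 21 and 22, immobilized Candida antarctica lipase B with 4 Å molecular sieves in tert-butyl methyl ether at 45 °C would acylate only the primary alcohol and give 23 directly. This fallback makes no new compound (F0).

Further compounds
F1 | step 10 | (3Z)-3-{[(TBDPS)oxy]methyl}-4-{2-(methoxycarbonyl)-5-methyl-3-[(TIPS)oxy]phenoxy}but-3-enoic acid | OC(=O)C/C(CO[Si](c1ccccc1)(c1ccccc1)C(C)(C)C)=C/Oc1cc(C)cc(O[Si](C(C)C)(C(C)C)C(C)C)c1C(=O)OC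
F2 | step 10 | (3Z)-3-{[(TBDPS)oxy]methyl}-4-{2-(methoxycarbonyl)-5-methyl-3-[(TIPS)oxy]phenoxy}but-3-enoyl chloride | ClC(=O)C/C(CO[Si](c1ccccc1)(c1ccccc1)C(C)(C)C)=C/Oc1cc(C)cc(O[Si](C(C)C)(C(C)C)C(C)C)c1C(=O)OC
F3 | step 3 | tert-butyl 3-hydroxy-2-(hydroxymethyl)propanoate | CC(C)(C)OC(=O)C(CO)CO
F4 | step 3 | tert-butyl 3-hydroxy-2-{[(TBDPS)oxy]methyl}propanoate (racemic) | CC(C)(C)OC(=O)C(CO)CO[Si](c1ccccc1)(c1ccccc1)C(C)(C)C
F0 | step 12 | none | none
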